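About 950 turnovers per lost catalyst is what the south-east flask allows at its full substrate charge. I call this the turnover allowance: the target formed per catalyst lost, which is the rate constant of complex breaking into enzyme and target, divided by the product of c(substrate) and the rate constant of substrate attacking the complex. Both steps leave the complex, so the amount of complex cancels. It is a total turnover number, set at the c(substrate) of the moment.

| flask | substrate | precatalyst | time |
|---|---|---|---|
| north-east | 0.10 M (fed, over 20 s) | 46 µM | 30 s |
| south | 0.30 M (fed, over 20 s) | 46 µM | 30 s |
| south-east | 0.80 M (fed, over 20 s) | 46 µM | 30 s |

    enzyme + target → enzyme + over-reaction product (k1 = 860 L mol⁻¹ s⁻¹)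
    substrate + complex → spent catalyst (k2 = 0.25 L mol⁻¹ s⁻¹)
    precatalyst → enzyme (k3 = 0.032 s⁻¹)
    complex → enzyme + target (k4 = 190 s⁻¹)
    substrate + enzyme ⇌ complex (K5 = 3.7 L mol⁻¹, k5 = 1.2 × 10⁵ L mol⁻¹ s⁻¹)

- percent here means substrate units held: one spent catalyst counts as two
- "hardly changes" means that all values lie within two and a half points (for a concentration: within two and a half percent of the largest)
- run time (north-east): 30 s

- [target] at the end for north-east, south, south-east, in this order
- the shape of the row from first to last (falls, then rises / hardly changes / rises all the way / falls all the way / rises, then falls)

In the first instants of the south-east flask, the precatalyst releases enzyme with a half-life of 21.7 s, while substrate arrives steadily over 20 s. Binding is the fast step: its reverse, at 32400 s⁻¹, runs far above the breakdown of complex at 190 s⁻¹. I therefore treat it as a rapid equilibrium, which at full charge puts 74.7% of the working catalyst in complex.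

In the middle, once the charge is in, a working catalyst in this flask has a half-life of 4.64 s. That is shorter than the precatalyst's, so in my reckoning losses follow release closely.

By 30 s, 28.4 µM has been released. As a first round I count it as spent, which gives 27.0 mM of target formed. Then I put that answer back: I take substrate at 0.773 M and estimate that 3.77 µM of the released catalyst is still working, so the second round gives 24.2 mM. I commit to that as a low figure, because halfway through the feed 0.400 M of substrate has been fed, and at that c(substrate) the allowance is 1900.

In the north-east flask the same product of release and allowance is 216 mM, above its charge of 0.10 M, so there I look to the speed of the round instead. My reckoning stops at this: release times allowance, a figure that sinks as the charge grows, at fixed precatalyst.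

The forecast gives 0.0166 M, 0.0305 M and 0.028 M, a row that rises, then falls, and says of the south-east flask “catalyst dies quickly”. Its last point stands above my 24.2 mM.

The flask gives 0.0166 M, 0.0308 M and 0.0284 M, so the row rises, then falls. In the south-east flask, spent catalyst holds 49.6% of the catalyst charged at 30.0 s. From 20.0 s to that time, this flask forms 9.96 mM of target and over-reaction product together while 10.2 µM of catalyst is spent. That reads 976 per catalyst, against an allowance of 986 at the end. In the north-east flask the allowance at the end is 9390, and the whole run reads 9670 per spent catalyst.

(The constants were chosen freely; the flask was simulated.)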